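## Retrosynthetic overview

- The strategy rests on the C4–O–C8 ether bridge across the ten-membered carbocycle (an 11-oxabicyclo[5.3.1]undecane). Its oxygen sits on C8, the β-carbon of the C19 γ-lactone, and the lactone γ-carbon C7 is bonded to the chlorine-bearing allylic carbon C6.
- Breaking O4–C8 (retro-oxa-Michael) uncovers a C8=C17 butenolide. Breaking C6–C7 (retro-vinylogous aldol) then opens the carbocycle to a seco hydroxy enal.
- The seco chain is cut at C2–C3 (boron aldol with a C3–C6/C16 ketone) and at C9–C10 (zirconium aldol with 4-formyl-3-methylbutenolide, after cuprate methylation at C1).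
- Ring order: ring A (bought as a cyclohexenone) and the lactone (bought as a tetronic acid), then the ten-membered carbocycle, then the tetrahydropyran. The last two close in one flask. C6–Cl, C3–OAc and C2–OH are adjusted at the end.

Key step: step 27

**Numbering and abbreviations.** Briarane numbering is used:
- C1 quaternary (C15 methyl), C2 carbinol, C3, C4 ether CH, C5(=C16), C6, C7 lactone O–CH, C8 ether carbon, C9, C10
- C11(=C20), C12, C13, C14, C17 (C18 methyl), C19 lactone C=O
- "Exo" is the pyran face turned away from the C3–C2–C1–C10–C9 bridge.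
- PMB = 4-methoxybenzyl, TBS = tert-butyldimethylsilyl, TES = triethylsilyl, TMS = trimethylsilyl.

**Assumption.** The lipase hydrolyses the R acetate faster, as the empirical size rule for secondary alcohols predicts with the carbonyl carbon as the larger flank. With the opposite preference, the S alcohol 7 would be collected directly from step 3 and step 4 dropped.

**Remark.** C6 of 38–40 is drawn as the equatorial (exo) carbinol. Its epimer in the bridged series is compound 42, and both converge at enone 41.

## Route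

Step 1
Reactants: 1 4-methoxybenzyl alcohol; 2 tributyl(iodomethyl)stannane
Product: 3 tributyl{[(4-methoxybenzyl)oxy]methyl}stannane
Conditions: NaH, THF–DMF, 0 °C → rt
Reagents that add atoms: none
Why: Williamson ether synthesis, in which the sodium alkoxide displaces the unhindered primary iodide next to tin and gives the storable precursor of the PMB-oxymethyl anion needed in steps 6 and 20.

Step 2
Reactants: 4 3-ethoxycyclohex-2-en-1-one
Product: 5 rac-6-acetoxy-3-ethoxycyclohex-2-en-1-one
Conditions: Mn(OAc)3·2H2O, benzene, reflux (Dean–Stark)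
Reagents that add atoms: manganese triacetate, CC(=O)[O-].CC(=O)[O-].CC(=O)[O-].[Mn+3]
Why: Oxidative α'-acetoxylation of an enone, in which the trivalent manganese enolate formed at the only enolisable α' position (C6) is oxidised and captured by acetate, so the racemic 6-acetate should be the only regioisomer.

Step 3
Reactants: 5 rac-6-acetoxy-3-ethoxycyclohex-2-en-1-one
Product: 6 (S)-6-acetoxy-3-ethoxycyclohex-2-en-1-one
Conditions: Amano lipase PS, pH 7 phosphate buffer–DMSO, rt, stopped near half conversion
Reagents that add atoms: none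
Why: Lipase-catalysed kinetic resolution by enantioselective ester hydrolysis, which should consume the R acetate and leave the S acetate (separated from the polar alcohol by chromatography), thereby fixing the centre that becomes C14.

Step 4
Reactants: 6 (S)-6-acetoxy-3-ethoxycyclohex-2-en-1-one
Product: 7 (S)-3-ethoxy-6-hydroxycyclohex-2-en-1-one
Conditions: K2CO3 (cat), EtOH, 0 °C
Reagents that add atoms: none
Why: Base-catalysed transesterification, run in ethanol so that any exchange at the vinylogous ester is degenerate and kept cold and brief so that the α-ketol stereocentre is not enolised.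

Step 5
Reactants: 7 (S)-3-ethoxy-6-hydroxycyclohex-2-en-1-one
Product: 8 (S)-6-(tert-butyldimethylsilyloxy)-3-ethoxycyclohex-2-en-1-one
Conditions: TBSCl, imidazole, DMF, rt
Reagents that add atoms: tert-butyldimethylsilyl chloride, CC(C)(C)[Si](C)(C)Cl
Why: Imidazole-promoted silylation of a secondary alcohol under conditions too mild to touch the stereocentre or the vinylogous ester.

Step 6
Reactants: 8 (S)-6-(tert-butyldimethylsilyloxy)-3-ethoxycyclohex-2-en-1-one; 3 tributyl{[(4-methoxybenzyl)oxy]methyl}stannane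
Product: 10 (S)-4-(tert-butyldimethylsilyloxy)-3-{[(4-methoxybenzyl)oxy]methyl}cyclohex-2-en-1-one, via tertiary carbinol adduct 9 (not isolated)
Conditions: 3, n-BuLi, THF, −78 °C; 8, −78 °C; then 1 M HCl, THF, 0 °C
Reagents that add atoms: water, O
Why: Tin–lithium exchange gives the α-alkoxymethyllithium, which adds 1,2 to the vinylogous ester, and mild acid hydrolysis with loss of ethanol transposes the enone (Stork–Danheiser sequence) without touching the silyloxy-bearing stereocentre.

Step 7
Reactants: 11 3-methyltetronic acid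
Product: 12 4-methyl-5-oxo-2,5-dihydrofuran-3-yl triflate
Conditions: Tf2O, iPr2NEt, CH2Cl2, −78 °C
Reagents that add atoms: triflic anhydride, O=S(=O)(OS(=O)(=O)C(F)(F)F)C(F)(F)F
Why: O-sulfonylation of the acidic vinylogous acid, which gives the enol triflate as the coupling handle at C8.

Step 8
Reactants: 12 4-methyl-5-oxo-2,5-dihydrofuran-3-yl triflate
Product: 13 3-methyl-4-vinylfuran-2(5H)-one
Conditions: Bu3SnCH=CH2, Pd(PPh3)4 (cat), LiCl, THF, reflux
Reagents that add atoms: tributyl(vinyl)stannane, C=C[Sn](CCCC)(CCCC)CCCC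
Why: Stille coupling of an electron-poor enol triflate, for which oxidative addition to zerovalent palladium is fast and chloride assists transmetalation.

Step 9
Reactants: 13 3-methyl-4-vinylfuran-2(5H)-one
Product: 15 4-formyl-3-methylfuran-2(5H)-one, via secondary ozonide 14 (not isolated)
Conditions: O3 (1 equiv, dye end point), CH2Cl2, −78 °C; Me2S, −78 °C → rt
Reagents that add atoms: ozone, [O-][O+]=O
Why: Ozonolysis with reductive work-up, selective because the terminal vinyl group is far more electron-rich than the tetrasubstituted ring alkene conjugated to the lactone carbonyl.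

Step 10
Reactants: 10 (S)-4-(tert-butyldimethylsilyloxy)-3-{[(4-methoxybenzyl)oxy]methyl}cyclohex-2-en-1-one
Product: 16 ring A trimethylsilyl enol ether (C10=C11) with quaternary C1
Conditions: Me2CuLi (CuI, MeLi), TMSCl, Et2O–THF, −78 → −20 °C; Et3N, pH 7 work-up
Reagents that add atoms: lithium dimethylcuprate, [Li+].C[Cu-]C; chlorotrimethylsilane, C[Si](C)(C)Cl
Why: Chlorosilane-accelerated conjugate addition of a Gilman cuprate, in which methyl is delivered anti to the neighbouring C14 silyloxy group to create quaternary C1 and the enolate is trapped regiospecifically as its silyl enol ether, free of copper salts for the next step.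

Step 11
Reactants: 16 ring A trimethylsilyl enol ether; 15 4-formyl-3-methylfuran-2(5H)-one
Product: 19 C11 ketone carrying the syn C9 carbinol–butenolide arm, via lithium enolate 17 (not isolated), via chlorozirconocene enolate 18 (not isolated)
Conditions: MeLi, THF, 0 °C; Cp2ZrCl2, −78 °C; 15, −78 °C; pH 7 buffer
Reagents that add atoms: none
Why: Zirconium-enolate aldol addition, in which methyllithium releases the regiodefined lithium enolate, exchange to the weakly basic zirconocene enolate avoids deprotonating the acidic butenolide aldehyde and gives the syn C9/C10 aldol that such enolates deliver whatever their geometry, and C10 is set by attack on the enolate face that carries only the C1 methyl group, opposite both the CH2OPMB arm and the C14 silyloxy group, which is also the thermodynamically preferred trans placement of the two arms.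

Step 12
Reactants: 19 C11 ketone carrying the C9 carbinol–butenolide arm
Product: 20 C9 triethylsilyl ether of 19
Conditions: TESOTf, 2,6-lutidine, CH2Cl2, −78 °C
Reagents that add atoms: triethylsilyl triflate, CC[Si](CC)(CC)OS(=O)(=O)C(F)(F)F
Why: Silyl triflate silylation with a hindered pyridine base, which blocks retro-aldol and dehydration of the β-hydroxy ketone and is too weakly basic to enolise the ketone or the butenolide.

Step 13
Reactants: 20 C9 triethylsilyl ether
Product: 21 C11(20) exocyclic methylene compound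
Conditions: Zn, CH2Br2, TiCl4, THF–CH2Cl2, 0 °C → rt
Reagents that add atoms: dibromomethane, BrCBr
Why: Takai–Lombardo methylenation, whose non-basic gem-dimetallic reagent converts the ketone without epimerising C10 or eliminating the β-silyloxy group and leaves the lactone carbonyl alone.

Step 14
Reactants: 21 C11(20) methylene compound
Product: 22 C9,C14 diol
Conditions: 48% aq HF, MeCN, 0 °C → rt
Reagents that add atoms: none
Why: Acidic fluoride desilylation, which removes both silyl ethers while the PMB ether, the butenolide (sensitive to basic fluoride) and the exocyclic alkene are retained.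

Step 15
Reactants: 22 C9,C14 diol
Product: 23 C9,C14 diacetate
Conditions: Ac2O, DMAP (cat), pyridine, rt
Reagents that add atoms: acetic anhydride, CC(=O)OC(C)=O
Why: DMAP-catalysed acetylation, forceful enough for the two hindered secondary alcohols yet with a base too weak to enolise the butenolide, installing two of the three final acetates early.

Step 16
Reactants: 23 C9,C14 diacetate
Product: 24 C2 primary alcohol
Conditions: DDQ, CH2Cl2–pH 7 buffer, 0 °C
Reagents that add atoms: none
Why: Oxidative cleavage of the electron-rich PMB ether with DDQ under buffered neutral conditions, which do not promote acetyl migration to the new primary hydroxyl.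

Step 17
Reactants: 24 C2 primary alcohol
Product: 25 C2 aldehyde of ring A with C11 methylene and C9, C14 acetates
Conditions: Dess–Martin periodinane, NaHCO3, CH2Cl2, 0 °C → rt
Reagents that add atoms: none
Why: Dess–Martin oxidation of a neopentyl alcohol under buffered conditions, giving an aldehyde on a quaternary carbon that cannot epimerise.

Step 18
Reactants: 26 2-methylenepropane-1,3-diol
Product: 27 2-[(triethylsilyloxy)methyl]prop-2-en-1-ol
Conditions: NaH (1 equiv), THF, rt; TESCl, 0 °C
Reagents that add atoms: chlorotriethylsilane, CC[Si](CC)(CC)Cl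
Why: Monosilylation of a symmetric diol through its sparingly soluble monosodium alkoxide, which favours a single silylation.

Step 19
Reactants: 27 2-[(triethylsilyloxy)methyl]prop-2-en-1-ol
Product: 28 2-[(triethylsilyloxy)methyl]acrolein
Conditions: MnO2, CH2Cl2, rt
Reagents that add atoms: none
Why: Manganese dioxide oxidation of an allylic alcohol, which stops at the enal and leaves the silyl ether intact.

Step 20
Reactants: 28 2-[(triethylsilyloxy)methyl]acrolein; 3 tributyl{[(4-methoxybenzyl)oxy]methyl}stannane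
Product: 29 rac-1-[(4-methoxybenzyl)oxy]-3-[(triethylsilyloxy)methyl]but-3-en-2-ol
Conditions: 3, n-BuLi, THF, −78 °C; 28, −78 °C; water
Reagents that add atoms: none
Why: Tin–lithium exchange followed by 1,2-addition of the hard α-alkoxymethyllithium to the enal, the new carbinol centre being irrelevant because it is oxidised in the next step.

Step 21
Reactants: 29 rac-1-[(4-methoxybenzyl)oxy]-3-[(triethylsilyloxy)methyl]but-3-en-2-ol
Product: 30 1-[(4-methoxybenzyl)oxy]-3-[(triethylsilyloxy)methyl]but-3-en-2-one (C3–C6 and C16)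
Conditions: Dess–Martin periodinane, NaHCO3, CH2Cl2, 0 °C, used directly
Reagents that add atoms: none
Why: Dess–Martin oxidation under neutral conditions, which spares the polymerisation-prone α-methylene ketone from nucleophiles and bases.

Step 22
Reactants: 30 C3–C6 ketone; 25 C2 aldehyde
Product: 32 2,3-syn aldol adduct holding the whole C2–C6 arm, via Z dibutylboron enolate 31 (not isolated)
Conditions: 30 (slight excess over boron reagent), Bu2BOTf, iPr2NEt, CH2Cl2, −78 °C; 25, −78 → 0 °C; MeOH–pH 7 buffer (no peroxide)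
Reagents that add atoms: none
Why: Boron-mediated aldol addition, in which the ketone can enolise only at C3, the Z enolate reacts through a chair-like six-membered transition state to give the 2,3-syn relationship, and the aldehyde face should be the one anti to the bulky C10 arm with the C15 methyl group flanking the incoming enolate (Felkin–Anh sense), which corresponds to the required C2 configuration.

Step 23
Reactants: 32 2,3-syn aldol adduct
Product: 33 C2 tert-butyldimethylsilyl ether
Conditions: TBSOTf, 2,6-lutidine, CH2Cl2, −78 → 0 °C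
Reagents that add atoms: tert-butyldimethylsilyl triflate, CC(C)(C)[Si](C)(C)OS(=O)(=O)C(F)(F)F
Why: Silyl triflate silylation of a hindered neopentyl carbinol, which blocks retro-aldol and keeps O2 from competing later for the butenolide β-carbon through its own six-membered oxa-Michael closure.

Step 24
Reactants: 33 C2 silyl ether, C4 ketone
Product: 34 3,4-anti C4 allylic alcohol
Conditions: Zn(BH4)2, Et2O, −78 → −30 °C
Reagents that add atoms: none
Why: Chelation-controlled 1,2-reduction, in which zinc ties the C4 carbonyl oxygen to the C3 PMB ether oxygen and hydride attacks the chelate from the side of the C3 hydrogen to give the 3,4-anti alcohol, while acetates and butenolide are not reduced at this temperature.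

Step 25
Reactants: 34 C4 allylic alcohol
Product: 35 C4,C6 diol
Conditions: PPTS, MeOH–CH2Cl2, 0 °C
Reagents that add atoms: none
Why: Acid-catalysed methanolysis of silyl ethers, which takes off the unhindered primary allylic TES ether far faster than the buried secondary TBS ether.

Step 26
Reactants: 35 C4,C6 diol
Product: 36 seco hydroxy enal with butenolide
Conditions: TEMPO (cat), PhI(OAc)2, CH2Cl2, rt, used directly
Reagents that add atoms: none
Why: Oxoammonium-mediated oxidation, whose steric demand selects the primary allylic alcohol over the secondary C4 carbinol and stops at the aldehyde.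

Step 27
Reactants: 36 seco hydroxy enal with butenolide
Product: 40 tetracyclic O4–C8 bridged lactone (6-exo carbinol; C2 OTBS; C3 OPMB), via silyloxyfuran enal 37 (not isolated), via macrocyclic bis-TMS ether 38 (not isolated), via macrocyclic butenolide diol 39 (not isolated)
Conditions: TMSOTf (6 equiv), iPr2NEt (4 equiv), CH2Cl2, 36 added by syringe pump (final 1 mM), −40 → 0 °C; then Bu4NF (excess), THF, −40 → 0 °C, same flask
Reagents that add atoms: none
Why: Proposed new method: TMSOTf and the hindered amine cap O4 and turn the butenolide of 36 into the aromatic 2-silyloxyfuran 37, surplus TMSOTf activates the non-enolisable C6 aldehyde so that furan carbon C7 attacks it to give macrocycle 38, and fluoride then strips both trimethylsilyl ethers so that O4 of 39 adds across the ring to C8 and the resulting lactone enolate is protonated at C17. The closest known reaction types are the silylative intramolecular vinylogous Mukaiyama aldol of butenolide aldehydes (known for small and common ring sizes only), the one-pot silyl triflate and amine Mukaiyama aldol, and the base- or fluoride-triggered oxa-Michael closure of tetrahydropyrans onto unsaturated lactones, whereas their merger into a ten-membered closure followed by bridging has no precedent. The carbocycle closes at C6–C7 in a 10-exo-trig mode at the carbonyl group (enol-endo for the furan), eased by the trans-diequatorial arms on ring A and by the sp2 centres C5, C8 and C17 in the chain, and the tetrahydropyran closes at O4–C8 in a 6-exo-trig mode. C8 is dictated by C4, because the five-carbon bridge C3–C2–C1–C10–C9 can span the new pyran only if C3 and C9 are cis and axial, C7 follows from the cis lactone–pyran fusion since only the epimer with C6 on the O4 face of the lactone can be bridged while the other can return through retro-aldol or furanolate epimerisation, C17 is set by reversible protonation that places the methyl group trans to C9, and C6 is not relied upon and is erased in step 28. The step needs attack through C7 rather than C17 and on C6 rather than on C16, which is secured by the innate reactivity of 2-silyloxyfurans at the unsubstituted 5-position (C17 is blocked by its methyl group) and by oxophilic activation of the enal that directs them to the carbonyl carbon, while slow addition at high dilution holds back dimerisation.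

Step 28
Reactants: 40 bridged lactone, C6 carbinol (with any 42 formed alongside)
Product: 41 C6 enone
Conditions: Dess–Martin periodinane, NaHCO3, CH2Cl2, 0 °C → rt
Reagents that add atoms: none
Why: Dess–Martin oxidation, which merges both C6 epimers into one α-methylene ketone under neutral conditions that should not trigger β-elimination of the C8 ether oxygen or epimerisation at C7.

Step 29
Reactants: 41 C6 enone
Product: 42 6-endo (axial) allylic alcohol
Conditions: NaBH4, CeCl3·7H2O, MeOH, −78 °C
Reagents that add atoms: none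
Why: Luche reduction, 1,2-selective for the enone, with hydride forced to approach from the exo face because the opposite face of the pyranone is covered by the C3–C2–C1–C10–C9 bridge, so that the hydroxyl ends up endo and axial.

Step 30
Reactants: 42 6-endo allylic alcohol
Product: 44 C6 allylic chloride, via allylic mesylate 43 (not isolated)
Conditions: MsCl, 2,4,6-collidine, LiCl, DMF, 0 °C → rt
Reagents that add atoms: lithium chloride, [Li+].[Cl-]
Why: In situ mesylation and SN2 displacement by chloride, chosen because the small sulfonylating agent can reach the crowded endo hydroxyl and because chloride can then enter only from the open exo face, giving the equatorial C6 chloride with inversion and relief of the syn-axial strain.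

Step 31
Reactants: 44 C6 allylic chloride
Product: 45 C3 alcohol
Conditions: DDQ, CH2Cl2–pH 7 buffer, 0 °C → rt
Reagents that add atoms: none
Why: Oxidative PMB ether cleavage with DDQ, to which the allylic chloride, the two exocyclic alkenes, the acetates and the TBS ether are inert.

Step 32
Reactants: 45 C3 alcohol
Product: 46 C3 acetate, C2 silyl ether
Conditions: Ac2O, DMAP (cat), pyridine, CH2Cl2, rt
Reagents that add atoms: acetic anhydride, CC(=O)OC(C)=O
Why: DMAP-catalysed acetylation of the only free hydroxyl, made regiochemically unambiguous by the silyl ether still in place at C2.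

Step 33
Reactants: 46 C3 acetate, C2 silyl ether
Product: 47 CNP0248899.1
Conditions: HF·pyridine, THF, 0 °C → rt
Reagents that add atoms: none
Why: Acidic fluoride desilylation, which frees the C2 hydroxyl without the basic conditions that could move the C3 acetate, open the lactone or displace the allylic chloride.

## Compound list

1 | 4-methoxybenzyl alcohol | COc1ccc(CO)cc1 | starting material
2 | tributyl(iodomethyl)stannane | CCCC[Sn](CCCC)(CCCC)CI | starting material
3 | tributyl{[(4-methoxybenzyl)oxy]methyl}stannane | CCCC[Sn](CCCC)(CCCC)COCc1ccc(OC)cc1 | intermediate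
4 | 3-ethoxycyclohex-2-en-1-one | CCOC1=CC(=O)CCC1 | starting material
5 | rac-6-acetoxy-3-ethoxycyclohex-2-en-1-one | CCOC1=CC(=O)C(OC(C)=O)CC1 | intermediate
6 | (S)-6-acetoxy-3-ethoxycyclohex-2-en-1-one | CCOC1=CC(=O)[C@@H](OC(C)=O)CC1 | intermediate
7 | (S)-3-ethoxy-6-hydroxycyclohex-2-en-1-one | CCOC1=CC(=O)[C@@H](O)CC1 | intermediate
8 | (S)-6-(tert-butyldimethylsilyloxy)-3-ethoxycyclohex-2-en-1-one | CCOC1=CC(=O)[C@@H](O[Si](C)(C)C(C)(C)C)CC1 | intermediate
9 | tertiary carbinol from 1,2-addition of PMB-oxymethyllithium to 8 (carbinol centre undefined) | CCOC1=CC(O)(COCc2ccc(OC)cc2)[C@@H](O[Si](C)(C)C(C)(C)C)CC1 | intermediate (not isolated)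
10 | (S)-4-(tert-butyldimethylsilyloxy)-3-{[(4-methoxybenzyl)oxy]methyl}cyclohex-2-en-1-one | O=C1CC[C@H](O[Si](C)(C)C(C)(C)C)C(COCc2ccc(OC)cc2)=C1 | intermediate
11 | 3-methyltetronic acid | CC1=C(O)COC1=O | starting material
12 | 4-methyl-5-oxo-2,5-dihydrofuran-3-yl triflate | CC1=C(OS(=O)(=O)C(F)(F)F)COC1=O | intermediate
13 | 3-methyl-4-vinylfuran-2(5H)-one | C=CC1=C(C)C(=O)OC1 | intermediate
14 | secondary ozonide (1,2,4-trioxolane) of 13 | CC1=C(C2OCOO2)COC1=O | intermediate (not isolated)
15 | 4-formyl-3-methylfuran-2(5H)-one (C7, C8, C9, C17, C18, C19) | CC1=C(C=O)COC1=O | intermediate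
16 | ring A TMS enol ether (C10=C11); quaternary C1 with CH3 trans and CH2OPMB cis to the C14 OTBS group | C[Si](C)(C)OC=1CC[C@H](O[Si](C)(C)C(C)(C)C)[C@@](COCc2ccc(OC)cc2)(C)C=1 | intermediate
17 | lithium enolate corresponding to 16 | [Li]OC=1CC[C@H](O[Si](C)(C)C(C)(C)C)[C@@](COCc2ccc(OC)cc2)(C)C=1 | intermediate (not isolated)
18 | chlorozirconocene enolate corresponding to 16 | Cl[Zr](OC=1CC[C@H](O[Si](C)(C)C(C)(C)C)[C@@](COCc2ccc(OC)cc2)(C)C=1)(C1C=CC=C1)C1C=CC=C1 | intermediate (not isolated)
19 | C11 ketone; C10 arm CH(OH)-butenolide trans to the CH2OPMB arm, C9/C10 syn; C14 OTBS | O=C1CC[C@H](O[Si](C)(C)C(C)(C)C)[C@@](COCc2ccc(OC)cc2)(C)[C@H]1[C@H](O)C1=C(C)C(=O)OC1 | intermediate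
20 | C9 TES ether of 19 | O=C1CC[C@H](O[Si](C)(C)C(C)(C)C)[C@@](COCc2ccc(OC)cc2)(C)[C@H]1[C@H](O[Si](CC)(CC)CC)C1=C(C)C(=O)OC1 | intermediate
21 | C11(20) methylene compound; C9 OTES, C14 OTBS, C2 OPMB | C=C1CC[C@H](O[Si](C)(C)C(C)(C)C)[C@@](COCc2ccc(OC)cc2)(C)[C@H]1[C@H](O[Si](CC)(CC)CC)C1=C(C)C(=O)OC1 | intermediate
22 | C9,C14 diol | C=C1CC[C@H](O)[C@@](COCc2ccc(OC)cc2)(C)[C@H]1[C@H](O)C1=C(C)C(=O)OC1 | intermediate
23 | C9,C14 diacetate, C2 OPMB | C=C1CC[C@H](OC(C)=O)[C@@](COCc2ccc(OC)cc2)(C)[C@H]1[C@H](OC(C)=O)C1=C(C)C(=O)OC1 | intermediate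
24 | C2 primary alcohol, C9,C14 diacetate | C=C1CC[C@H](OC(C)=O)[C@@](CO)(C)[C@H]1[C@H](OC(C)=O)C1=C(C)C(=O)OC1 | intermediate
25 | C2 aldehyde, C9,C14 diacetate, C11 methylene | C=C1CC[C@H](OC(C)=O)[C@@](C=O)(C)[C@H]1[C@H](OC(C)=O)C1=C(C)C(=O)OC1 | intermediate
26 | 2-methylenepropane-1,3-diol | C=C(CO)CO | starting material
27 | 2-[(triethylsilyloxy)methyl]prop-2-en-1-ol | C=C(CO)CO[Si](CC)(CC)CC | intermediate
28 | 2-[(triethylsilyloxy)methyl]acrolein | C=C(C=O)CO[Si](CC)(CC)CC | intermediate
29 | rac-1-[(4-methoxybenzyl)oxy]-3-[(triethylsilyloxy)methyl]but-3-en-2-ol | C=C(CO[Si](CC)(CC)CC)C(O)COCc1ccc(OC)cc1 | intermediate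
30 | 1-[(4-methoxybenzyl)oxy]-3-[(triethylsilyloxy)methyl]but-3-en-2-one | C=C(CO[Si](CC)(CC)CC)C(=O)COCc1ccc(OC)cc1 | intermediate
31 | Z dibutylboron enolate of 30 (OB and OPMB cis) | C=C(CO[Si](CC)(CC)CC)/C(OB(CCCC)CCCC)=C/OCc1ccc(OC)cc1 | intermediate (not isolated)
32 | aldol adduct: C2 OH and C3 OPMB syn, C4 ketone, C5=C16, C6 OTES | C=C1CC[C@H](OC(C)=O)[C@@]([C@@H](O)[C@H](OCc2ccc(OC)cc2)C(=O)C(=C)CO[Si](CC)(CC)CC)(C)[C@H]1[C@H](OC(C)=O)C1=C(C)C(=O)OC1 | intermediate
33 | C2 TBS ether of 32 | C=C1CC[C@H](OC(C)=O)[C@@]([C@@H](O[Si](C)(C)C(C)(C)C)[C@H](OCc2ccc(OC)cc2)C(=O)C(=C)CO[Si](CC)(CC)CC)(C)[C@H]1[C@H](OC(C)=O)C1=C(C)C(=O)OC1 | intermediate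
34 | C4 allylic alcohol, 3,4-anti | C=C1CC[C@H](OC(C)=O)[C@@]([C@@H](O[Si](C)(C)C(C)(C)C)[C@H](OCc2ccc(OC)cc2)[C@H](O)C(=C)CO[Si](CC)(CC)CC)(C)[C@H]1[C@H](OC(C)=O)C1=C(C)C(=O)OC1 | intermediate
35 | C4,C6 diol | C=C1CC[C@H](OC(C)=O)[C@@]([C@@H](O[Si](C)(C)C(C)(C)C)[C@H](OCc2ccc(OC)cc2)[C@H](O)C(=C)CO)(C)[C@H]1[C@H](OC(C)=O)C1=C(C)C(=O)OC1 | intermediate
36 | seco hydroxy enal (C4 OH, C6 aldehyde) with butenolide | C=C1CC[C@H](OC(C)=O)[C@@]([C@@H](O[Si](C)(C)C(C)(C)C)[C@H](OCc2ccc(OC)cc2)[C@H](O)C(=C)C=O)(C)[C@H]1[C@H](OC(C)=O)C1=C(C)C(=O)OC1 | intermediate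
37 | 2-(trimethylsilyloxy)furan form of 36 with C4 OTMS | C=C1CC[C@H](OC(C)=O)[C@@]([C@@H](O[Si](C)(C)C(C)(C)C)[C@H](OCc2ccc(OC)cc2)[C@H](O[Si](C)(C)C)C(=C)C=O)(C)[C@H]1[C@H](OC(C)=O)c1coc(O[Si](C)(C)C)c1C | intermediate (not isolated)
38 | ten-membered carbocyclic butenolide, C4 and C6 OTMS | C=C1CC[C@H](OC(C)=O)[C@@]2(C)[C@H]1[C@H](OC(C)=O)C1=C(C)C(=O)O[C@H]1[C@@H](O[Si](C)(C)C)C(=C)[C@@H](O[Si](C)(C)C)[C@@H](OCc1ccc(OC)cc1)[C@@H]2O[Si](C)(C)C(C)(C)C | intermediate (not isolated)
39 | ten-membered carbocyclic butenolide, C4,C6 diol | C=C1CC[C@H](OC(C)=O)[C@@]2(C)[C@H]1[C@H](OC(C)=O)C1=C(C)C(=O)O[C@H]1[C@@H](O)C(=C)[C@@H](O)[C@@H](OCc1ccc(OC)cc1)[C@@H]2O[Si](C)(C)C(C)(C)C | intermediate (not isolated)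
40 | O4–C8 bridged tetracyclic lactone, 6-exo (equatorial) carbinol | C=C1CC[C@H](OC(C)=O)[C@@]2(C)[C@H]1[C@H](OC(C)=O)[C@@]13O[C@H](C(=C)[C@H](O)[C@@H]1OC(=O)[C@@H]3C)[C@@H](OCc1ccc(OC)cc1)[C@@H]2O[Si](C)(C)C(C)(C)C | intermediate
41 | bridged lactone, C6 ketone conjugated with C5=C16 | C=C1CC[C@H](OC(C)=O)[C@@]2(C)[C@H]1[C@H](OC(C)=O)[C@@]13O[C@H](C(=C)C(=O)[C@@H]1OC(=O)[C@@H]3C)[C@@H](OCc1ccc(OC)cc1)[C@@H]2O[Si](C)(C)C(C)(C)C | intermediate
42 | bridged lactone, 6-endo (axial) carbinol | C=C1CC[C@H](OC(C)=O)[C@@]2(C)[C@H]1[C@H](OC(C)=O)[C@@]13O[C@H](C(=C)[C@@H](O)[C@@H]1OC(=O)[C@@H]3C)[C@@H](OCc1ccc(OC)cc1)[C@@H]2O[Si](C)(C)C(C)(C)C | intermediate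
43 | 6-endo allylic mesylate | C=C1CC[C@H](OC(C)=O)[C@@]2(C)[C@H]1[C@H](OC(C)=O)[C@@]13O[C@H](C(=C)[C@@H](OS(C)(=O)=O)[C@@H]1OC(=O)[C@@H]3C)[C@@H](OCc1ccc(OC)cc1)[C@@H]2O[Si](C)(C)C(C)(C)C | intermediate (not isolated)
44 | C6 allylic chloride (exo, equatorial), C3 OPMB, C2 OTBS | C=C1CC[C@H](OC(C)=O)[C@@]2(C)[C@H]1[C@H](OC(C)=O)[C@@]13O[C@H](C(=C)[C@H](Cl)[C@@H]1OC(=O)[C@@H]3C)[C@@H](OCc1ccc(OC)cc1)[C@@H]2O[Si](C)(C)C(C)(C)C | intermediate
45 | C3 alcohol, C2 OTBS | C=C1CC[C@H](OC(C)=O)[C@@]2(C)[C@H]1[C@H](OC(C)=O)[C@@]13O[C@H](C(=C)[C@H](Cl)[C@@H]1OC(=O)[C@@H]3C)[C@@H](O)[C@@H]2O[Si](C)(C)C(C)(C)C | intermediate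
46 | C3 acetate, C2 OTBS | C=C1CC[C@H](OC(C)=O)[C@@]2(C)[C@H]1[C@H](OC(C)=O)[C@@]13O[C@H](C(=C)[C@H](Cl)[C@@H]1OC(=O)[C@@H]3C)[C@@H](OC(C)=O)[C@@H]2O[Si](C)(C)C(C)(C)C | intermediate
47 | CNP0248899.1 | C=C1CC[C@H](OC(C)=O)[C@@]2(C)[C@H]1[C@H](OC(C)=O)[C@@]13O[C@H](C(=C)[C@H](Cl)[C@@H]1OC(=O)[C@@H]3C)[C@@H](OC(C)=O)[C@@H]2O | target

## Step count and risks

Total step count: 33.
Longest linear sequence: 25 steps (4 → 47 through steps 2–6, 10–17 and 22–33).

**Steps most likely to fail**

**1. Step 27.**

*What may go wrong.*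
- The ten-membered closure may lose out to oligomerisation.
- The C9 acetate, which becomes furfuryl-type once the silyloxyfuran is formed, may ionise.
- The macrocycle may reopen by retro-aldol during the fluoride stage, before the ether bridge is closed.

*Fallback (known chemistry only).* The C6–C7 bond is made first and intermolecularly. The carbocycle is then closed at C4–C5 by a Nozaki–Hiyama–Kishi reaction, an established closure for ten-membered and oxygen-bridged medium carbocycles that leaves an exocyclic methylene next to the new carbinol. It sets out from diacetate 23.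

TBSOTf and Et3N give the tert-butyldimethylsilyloxyfuran F1. A BF3·OEt2-promoted vinylogous Mukaiyama aldol with 2-iodoprop-2-enal gives the syn iodoallylic carbinol F2, whose C7 epimers are separated or equilibrated with DBU. TESOTf and 2,6-lutidine give the C6 triethylsilyl ether F3. DDQ gives the C2 primary alcohol F4, and Dess–Martin periodinane gives the C2 aldehyde F5.

The titanium enolate (TiCl4, iPr2NEt, N-methylpyrrolidinone) of the glycolyl auxiliary N-{[(4-methoxybenzyl)oxy]acetyl}-(S)-4-benzylthiazolidine-2-thione F6 sets C2 and C3 under reagent control and gives the syn aldol adduct F7. TBSOTf gives the C2 silyl ether F8. DIBAL-H at −78 °C reduces the activated imide to the C4 aldehyde F9.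

CrCl2 with catalytic NiCl2 in DMSO–THF at high dilution gives the macrocyclic C4 allylic alcohol F10. Bu4NF then removes the C6 silyl ether and triggers the 6-exo oxa-Michael closure. The route is rejoined at 42.

**2. Step 22.**

*What may go wrong.*
- The facial selectivity at the neopentyl aldehyde may be poor or reversed, since Z enolates tend to oppose Felkin–Anh control.
- The addition may be sluggish.
- The butenolide may be enolised and then undergo a six-membered intramolecular vinylogous aldol onto C2.

*Fallback.* Substrate control is replaced by auxiliary control, and the C4–C5 bond is made afterwards. It sets out from aldehyde 25.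

The titanium enolate of the glycolyl auxiliary F6 gives the syn aldol adduct F11. TBSOTf gives the C2 silyl ether F12, and DIBAL-H at −78 °C gives the C4 aldehyde F13. Nozaki–Hiyama–Kishi coupling (CrCl2, catalytic NiCl2, DMF) with triethyl[(2-iodoallyl)oxy]silane F14, made from 2-iodoprop-2-en-1-ol and TESCl, should add in the Felkin–Anh sense to the α-alkoxy aldehyde. This gives the 3,4-anti carbinol, so the route is rejoined at 34.

**3. Step 30.**

*What may go wrong.*
- The crowded endo hydroxyl may resist activation.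
- The axial leaving group, aligned with the C5=C16 π bond, may be displaced with allylic transposition so that chloride ends up on C16.

*Fallback.* The transposition is used on purpose. It sets out from carbinol 40 (42 serves equally, so steps 28 and 29 are not needed).

Ph3SiOReO3-catalysed 1,3-transposition of the allylic alcohol in Et2O should give the more substituted C5=C6 alkene with a primary C16 alcohol F15. SOCl2 in Et2O then converts it through the chlorosulfite by the cyclic SNi′ pathway. Chloride is delivered to C6 from the open exo face and the C5=C16 methylene is regenerated. The route is rejoined at 44.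

## Further compounds

F1 | step 27 | tert-butyldimethylsilyloxyfuran from 23 | C=C1CC[C@H](OC(C)=O)[C@@](COCc2ccc(OC)cc2)(C)[C@H]1[C@H](OC(C)=O)c1coc(O[Si](C)(C)C(C)(C)C)c1C
F2 | step 27 | syn iodoallylic carbinol (C6 OH, C5 iodide) | C=C1CC[C@H](OC(C)=O)[C@@](COCc2ccc(OC)cc2)(C)[C@H]1[C@H](OC(C)=O)C1=C(C)C(=O)O[C@H]1[C@H](O)C(I)=C
F3 | step 27 | C6 triethylsilyl ether | C=C1CC[C@H](OC(C)=O)[C@@](COCc2ccc(OC)cc2)(C)[C@H]1[C@H](OC(C)=O)C1=C(C)C(=O)O[C@H]1[C@H](O[Si](CC)(CC)CC)C(I)=C
F4 | step 27 | C2 primary alcohol | C=C1CC[C@H](OC(C)=O)[C@@](CO)(C)[C@H]1[C@H](OC(C)=O)C1=C(C)C(=O)O[C@H]1[C@H](O[Si](CC)(CC)CC)C(I)=C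
F5 | step 27 | C2 aldehyde | C=C1CC[C@H](OC(C)=O)[C@@](C=O)(C)[C@H]1[C@H](OC(C)=O)C1=C(C)C(=O)O[C@H]1[C@H](O[Si](CC)(CC)CC)C(I)=C
F6 | step 27 | N-{[(4-methoxybenzyl)oxy]acetyl}-(S)-4-benzylthiazolidine-2-thione | COc1ccc(COCC(=O)N2[C@@H](Cc3ccccc3)CSC2=S)cc1
F7 | step 27 | syn aldol adduct with auxiliary | C=C1CC[C@H](OC(C)=O)[C@@]([C@@H](O)[C@H](OCc2ccc(OC)cc2)C(=O)N2[C@@H](Cc3ccccc3)CSC2=S)(C)[C@H]1[C@H](OC(C)=O)C1=C(C)C(=O)O[C@H]1[C@H](O[Si](CC)(CC)CC)C(I)=C
F8 | step 27 | C2 silyl ether of F7 | C=C1CC[C@H](OC(C)=O)[C@@]([C@@H](O[Si](C)(C)C(C)(C)C)[C@H](OCc2ccc(OC)cc2)C(=O)N2[C@@H](Cc3ccccc3)CSC2=S)(C)[C@H]1[C@H](OC(C)=O)C1=C(C)C(=O)O[C@H]1[C@H](O[Si](CC)(CC)CC)C(I)=C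
F9 | step 27 | C4 aldehyde with C5 vinyl iodide | C=C1CC[C@H](OC(C)=O)[C@@]([C@@H](O[Si](C)(C)C(C)(C)C)[C@H](OCc2ccc(OC)cc2)C=O)(C)[C@H]1[C@H](OC(C)=O)C1=C(C)C(=O)O[C@H]1[C@H](O[Si](CC)(CC)CC)C(I)=C
F10 | step 27 | macrocyclic C4 allylic alcohol, C6 OTES | C=C1CC[C@H](OC(C)=O)[C@@]2(C)[C@H]1[C@H](OC(C)=O)C1=C(C)C(=O)O[C@H]1[C@H](O[Si](CC)(CC)CC)C(=C)[C@@H](O)[C@@H](OCc1ccc(OC)cc1)[C@@H]2O[Si](C)(C)C(C)(C)C
F11 | step 22 | syn aldol adduct of 25 with auxiliary | C=C1CC[C@H](OC(C)=O)[C@@]([C@@H](O)[C@H](OCc2ccc(OC)cc2)C(=O)N2[C@@H](Cc3ccccc3)CSC2=S)(C)[C@H]1[C@H](OC(C)=O)C1=C(C)C(=O)OC1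
F12 | step 22 | C2 silyl ether of F11 | C=C1CC[C@H](OC(C)=O)[C@@]([C@@H](O[Si](C)(C)C(C)(C)C)[C@H](OCc2ccc(OC)cc2)C(=O)N2[C@@H](Cc3ccccc3)CSC2=S)(C)[C@H]1[C@H](OC(C)=O)C1=C(C)C(=O)OC1
F13 | step 22 | C4 aldehyde | C=C1CC[C@H](OC(C)=O)[C@@]([C@@H](O[Si](C)(C)C(C)(C)C)[C@H](OCc2ccc(OC)cc2)C=O)(C)[C@H]1[C@H](OC(C)=O)C1=C(C)C(=O)OC1
F14 | step 22 | triethyl[(2-iodoallyl)oxy]silane | C=C(I)CO[Si](CC)(CC)CC
F15 | step 30 | transposed C16 primary allylic alcohol with C5=C6 | C=C1CC[C@H](OC(C)=O)[C@@]2(C)[C@H]1[C@H](OC(C)=O)[C@@]13O[C@H](C(CO)=C[C@@H]1OC(=O)[C@@H]3C)[C@@H](OCc1ccc(OC)cc1)[C@@H]2O[Si](C)(C)C(C)(C)C
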